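## Structural features

The target is a neoflavone. Benzo ring A (C4a to C8a) is fused to an α-pyranone ring B (O1, C2, C3, C4), and a pendant aryl ring is joined to C4 through the C4–C1' bond. Ring A carries methoxy groups on C5, C7 and C8 and hydrogen only on C6, so O1 on C8a stands at the end of a run of three neighbouring oxygenated carbons (C8a, C8, C7), with a fourth oxygen alone on C5. The pendant ring has the isovanillyl pattern, 3'-OH and 4'-OMe. There is no stereocentre; the C5 methoxy group twists the pendant ring out of the coumarin plane, but that ring has no ortho substituent, so no stable axis is expected. The fragile elements are the lactone (opened by alkali), the single free phenol, and the electron-rich ring A, which is easily oxidised once it bears a free hydroxyl. The real difficulty is differentiation among six aryl oxygens: one (O1) must end in the lactone, one (on C3') as a free hydroxyl, and four as methyl ethers in a fixed pattern. The key step exploits the fact that C2 is a carbonyl carbon with only two skeletal neighbours, O1 and C3. A phenol oxygen on C8a and a terminal vinylic CH2 that becomes C3 face each other across C4a and C4 and can be bridged by one molecule of CO.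

## Logic of the disconnections

12 to 11. The O–CH2 bond of a benzyl ether on the C3' oxygen is cut. The one free hydroxyl of 12 cannot come from a late selective demethylation among five methyl ethers, so it is carried under a mask. A benzyl ether is preferred to an arenesulfonate or an ester: it is inert to organomagnesium reagents (which can attack a sulfonate at sulfur), to acid and to the palladium/quinone conditions, and it is removed under neutral conditions, so the lactone never meets hydroxide. Leaving the C3' hydroxyl free would save a step but would offer palladium and the quinone a second phenol; the mask is kept for safety. The forward step must spare the C3=C4 double bond.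

11 to 9 and 10. The bonds O1–C2 and C2–C3 are cut, which removes the whole of ring B in one operation. What is left is a 2-(1-arylvinyl)phenol and a one-carbon unit, so the lactone carbonyl need not be carried through earlier steps. The forward step must be oxidative, must tolerate a very electron-rich phenol, and must join the carbonyl to the CH2 terminus and not to the diaryl-substituted carbon.

9 to 8 to 4 and 7. The C3=C4 double bond is traced to loss of water from a tertiary carbinol, and the bond from the carbinol carbon (future C4) to C1' is then cut. This divides the molecule into two arenes of similar size, one a methyl ketone that already holds C4, C3 and the whole of ring A, the other a simple aryl nucleophile. Dehydration can go only one way because the methyl group is the sole source of β-hydrogen. The forward step needs addition to a hindered, enolisable ketone to outrun proton transfer, and one extra equivalent of nucleophile for the phenol proton.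

7 to 6 to 5. The C–Mg bond is traced to a C–Br bond and the benzyl O–C bond is cut. The bromine of 5 already sits para to the methoxy group and meta to the hydroxyl, so the isovanillyl pattern is bought, not made. The forward demand is ordinary O-alkylation and magnesium insertion.

4 to 3 to 1 and 2. The hydroxyl that becomes O1 is traced to a methyl ether, and the aryl–acyl bond (C4a to the future C4) is cut. The two ring hydrogens of 1 are equivalent, so acylation can give only one ketone, and the carbonyl then serves as the handle that picks out an ortho ether for cleavage. The gain is a direct entry to the whole ring A pattern from one symmetrical arene. The forward step must cleave the ortho methoxy group next to the other methoxy group (future O1), not the one next to hydrogen (future C5 methoxy), and must stop after one cleavage.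

## Other disconnections considered

Alternative 1: The cut is C7–C8, so ring A is built from an open chain hidden in a pyranone. In the forward step methoxide would open 6-[3-(benzyloxy)-4-methoxyphenyl]-4-methoxy-5-(methoxyacetyl)-2H-pyran-2-one (A2) to a triketo ester. The methoxymethylene carbon of that ester would then close onto the ester carbonyl in a Claisen condensation, and enolisation would give the benzophenone A1.
- In its favour: the oxygen pattern of ring A is written into the chain. The C8 methoxy group comes from the methoxyacetyl unit and the C5 methoxy group from the pyranone enol ether. The two hydroxyls of A1 differ sharply (C8a–OH chelated to the ketone, C7–OH not), so the C7 oxygen could be methylated selectively. On the placing of the free phenol this plan is better than the chosen one, which must choose between two ortho ethers. It is also metal-free and gas-free, and there it is the equal or the better in operational terms.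
- Against it: A2 is a fully substituted pyranone that has to be made first, with an acyl group at C5, which is not the naturally nucleophilic position of a 4-methoxypyranone. The required nucleophile is the less acidic of the enolisable carbons of the triketo ester, and aldol closure onto the aroyl ketone can compete.
- Comparison: A1 still lacks ring B, so methylation, a two-carbon lactone annulation and debenzylation would follow. The chosen plan buys ring A and builds only ring B; this plan builds a ring that can be bought and then still has to build ring B. Step economy is clearly worse.

Alternative 2: The cut is C5–C4a, with ring A formed by a pericyclic cascade. In the forward step, heating the cyclobutenone A4 (from a lithiated dihydropyran and a methoxycyclobutenedione) would open the four-membered ring to a dienylketene. Six-electron electrocyclisation and tautomerisation would then give the chromane-5,8-diol A3 as a mixture of diastereomers.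
- In its favour: the step needs no catalyst, only heat. Every ring A oxygen is placed by the connectivity of the four-membered ring, so there is no regiochemical question in ring A; on that point it is better than the chosen plan. The C4 aryl group and the ring B oxygen arrive already attached, so it is convergent.
- Against it: A3 has ring B at the wrong oxidation level twice over, an acetal at C2 and a saturated C3–C4 bond. After double O-methylation the acetal would have to be oxidised to the lactone and the ring dehydrogenated. Two stereocentres (C2, C4) are made only to be destroyed. The hydroquinone is air-sensitive, and the vinyllithium has to be generated next to a benzyl ether and a methoxyarene, both of which can be metalated.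
- Comparison: the mechanism is elegant and well behaved for simple cases, and equal to the chosen plan in bond-forming power (one ring, one C–C bond). Redox economy and step count are much worse, since the chosen key step delivers ring B at the final oxidation level.

Alternative 3: The cut is C8a–O1, with the oxygen inserted late. In the forward step a peracid would convert the indanone A6 into the dihydrocoumarin A5 by Baeyer–Villiger migration of the ring A carbon.
- In its favour: the migrating aryl carbon has ortho and para methoxy groups and should migrate in preference to the CH2 group. O1 is introduced by the oxidation itself, so all three ring A methoxy groups can be in place from the start and no selective ether cleavage is needed; on that point it is better than the chosen plan. The reagents are classical and no pressurised CO is needed, which is also a point in its favour.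
- Against it: A5 is a dihydrocoumarin whose C4 stereocentre is formed only to be removed, so a dehydrogenation of an electron-rich substrate must follow. The peracid meets a very electron-rich arene, and the ketone is deactivated by ortho and para donors. The sulfonate must finally be cleaved with base, which opens the lactone.
- Comparison: the step count is about equal to the chosen plan once the indanone synthesis is included. The chosen plan is ahead on redox economy, since no dehydrogenation is needed, and on the mildness of the last step. It is behind on the regiochemical certainty of the O1 oxygen.

Key step: step 4

Remark: in 3 the methoxy group lying between the acetyl group and a neighbouring methoxy group is taken to be the one cleaved under aluminium chelation, as is usual for aryl ketones of this substitution type.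

## Route

Step 1
Reactants: 1 1,2,3,5-tetramethoxybenzene; 2 acetyl chloride
Product: 4 1-(2-hydroxy-3,4,6-trimethoxyphenyl)ethanone, via 2,3,4,6-tetramethoxyacetophenone 3 (not isolated)
Conditions: AlCl3 (2.5 equiv), Et2O, 0 °C to rt; 1 M HCl
Reagents that add atoms: none
Why: Friedel–Crafts acylation at one of the two equivalent ring positions gives 3; aluminium then chelates the ketone and an ortho ether oxygen, and chloride removes the methyl group of the more crowded ortho methoxy group (twisted out of conjugation between acyl and methoxy), after which the chelated aluminium phenoxide occupies the carbonyl and should stop a second cleavage.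

Step 2
Reactants: 5 5-bromo-2-methoxyphenol
Product: 6 2-(benzyloxy)-4-bromo-1-methoxybenzene
Conditions: BnBr (1.1 equiv), K2CO3 (1.5 equiv), DMF, rt
Reagents that add atoms: benzyl bromide, BrCc1ccccc1
Why: Williamson ether synthesis on a phenoxide with a reactive benzylic halide; the aryl bromide is untouched.

Step 3
Reactants: 6 2-(benzyloxy)-4-bromo-1-methoxybenzene; 4 1-(2-hydroxy-3,4,6-trimethoxyphenyl)ethanone
Product: 9 2-{1-[3-(benzyloxy)-4-methoxyphenyl]ethenyl}-3,5,6-trimethoxyphenol, via arylmagnesium bromide 7 (not isolated), via tertiary carbinol 8 (not isolated)
Conditions: 6 (2.6 equiv), Mg, THF, 50 °C; then 4, THF, 0 °C to rt; 1 M HCl, 0 °C; crude carbinol, TsOH·H2O (5 mol %), toluene, 40 °C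
Reagents that add atoms: none
Why: Grignard addition, in which the first equivalent of 7 deprotonates the phenol and the magnesium-chelated ketone accepts the second to give racemic 8. Acid-catalysed E1 dehydration through a doubly benzylic cation, stabilised by ortho and para oxygen, should then give the 1,1-diarylethene as the only possible alkene and erase the stereocentre.

Step 4
Reactants: 9 2-{1-[3-(benzyloxy)-4-methoxyphenyl]ethenyl}-3,5,6-trimethoxyphenol; 10 carbon monoxide
Product: 11 4-[3-(benzyloxy)-4-methoxyphenyl]-5,7,8-trimethoxy-2H-chromen-2-one
Conditions: Pd(OAc)2 (5 mol %), 1,4-benzoquinone (1.5 equiv), CO (7 bar), MeCN, 100 °C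
Reagents that add atoms: none
Why: This is the palladium-catalysed oxidative cyclocarbonylation of a 2-vinylphenol to a coumarin, a known reaction type, applied here to a 1,1-diarylethene. Divalent palladium exchanges acetate for the phenoxide of 9, CO inserts into the Pd–O bond to give an aryloxycarbonylpalladium species, and this adds across the tethered alkene with the acyl carbon bonding to the terminal CH2 and palladium to the diaryl-substituted carbon. Ring B therefore closes by a 6-endo-trig acylpalladation, O1–C2 coming from the CO insertion and C2–C3 from the alkene insertion. Syn β-hydride elimination of a C3 hydrogen sets the C3=C4 double bond, and the palladium hydride collapses to zerovalent palladium, which 1,4-benzoquinone returns to the divalent state. A second pathway, phenoxide-directed palladation of the terminal vinylic C–H bond followed by CO insertion and C–O reductive elimination, would form the same two bonds. Regiochemistry is held by three things: insertion into a 1,1-diarylethene puts the incoming carbon on the unsubstituted terminus, the competing 5-exo closure would leave an alkylpalladium without β-hydrogen and so without a productive exit, and C3 is the only carbon with hydrogen to lose. No stereocentre is formed, and the twist of ring A out of the alkene plane places O1 above the π face, which suits the insertion. The selectivity that has to be won is chemoselectivity, carbonylation against oxidation or quinone arylation of the electron-rich phenol; it is served by the absence of base and water, by only a small excess of quinone, and by the benzyl ether, which keeps the second phenol out of reach of palladium.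

Step 5
Reactants: 11 4-[3-(benzyloxy)-4-methoxyphenyl]-5,7,8-trimethoxy-2H-chromen-2-one
Product: 12 4-(3-hydroxy-4-methoxyphenyl)-5,7,8-trimethoxy-2H-chromen-2-one (3'-hydroxy-5,7,8,4'-tetramethoxy-4-phenylcoumarin)
Conditions: H2 (1 atm), 10% Pd/C, EtOAc–MeOH, rt
Reagents that add atoms: none
Why: Catalytic hydrogenolysis of the benzylic C–O bond under neutral conditions; the trisubstituted, conjugated and hindered C3=C4 bond should react much more slowly, and the methyl ethers and the lactone are inert.

## Compound list

1 | 1,2,3,5-tetramethoxybenzene | COc1cc(OC)c(OC)c(OC)c1 | starting material
2 | acetyl chloride | CC(Cl)=O | starting material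
3 | 1-(2,3,4,6-tetramethoxyphenyl)ethanone (2,3,4,6-tetramethoxyacetophenone) | CC(=O)c1c(OC)cc(OC)c(OC)c1OC | intermediate (not isolated)
4 | 1-(2-hydroxy-3,4,6-trimethoxyphenyl)ethanone | CC(=O)c1c(OC)cc(OC)c(OC)c1O | intermediate
5 | 5-bromo-2-methoxyphenol | COc1ccc(Br)cc1O | starting material
6 | 2-(benzyloxy)-4-bromo-1-methoxybenzene | COc1ccc(Br)cc1OCc1ccccc1 | intermediate
7 | [3-(benzyloxy)-4-methoxyphenyl]magnesium bromide | COc1ccc([Mg]Br)cc1OCc1ccccc1 | intermediate (not isolated)
8 | 1-[3-(benzyloxy)-4-methoxyphenyl]-1-(2-hydroxy-3,4,6-trimethoxyphenyl)ethan-1-ol (racemic) | CC(O)(c1ccc(OC)c(OCc2ccccc2)c1)c1c(OC)cc(OC)c(OC)c1O | intermediate (not isolated)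
9 | 2-{1-[3-(benzyloxy)-4-methoxyphenyl]ethenyl}-3,5,6-trimethoxyphenol | C=C(c1ccc(OC)c(OCc2ccccc2)c1)c1c(OC)cc(OC)c(OC)c1O | intermediate
10 | carbon monoxide | [C-]#[O+] | starting material
11 | 4-[3-(benzyloxy)-4-methoxyphenyl]-5,7,8-trimethoxy-2H-chromen-2-one | COc1ccc(-c2cc(=O)oc3c(OC)c(OC)cc(OC)c23)cc1OCc1ccccc1 | intermediate
12 | 4-(3-hydroxy-4-methoxyphenyl)-5,7,8-trimethoxy-2H-chromen-2-one | COc1ccc(-c2cc(=O)oc3c(OC)c(OC)cc(OC)c23)cc1O | target

## Step count and risks

Total step count: 5. Longest linear sequence: 4 steps (steps 1, 3, 4, 5 from 1, or steps 2, 3, 4, 5 from 5).

Step 4 (key step). The likely failure is oxidative consumption of the substrate. Ring A of 9 is a tetra-oxygenated phenol, and electron transfer to the quinone or to divalent palladium, oxidative coupling, or addition of the nucleophilic arene to benzoquinone may run faster than carbonylation. This is the more likely because the two ortho substituents beside the vinyl group slow the alkene insertion. The fallback builds ring B before the aryl group is attached; it sets out from 4 and returns at 11. Ketone 4 is condensed with diethyl carbonate and NaH in toluene at reflux (C-acylation and lactonisation) to 4-hydroxy-5,7,8-trimethoxy-2H-chromen-2-one F1. Tf2O and Et3N in CH2Cl2 at 0 °C then give 5,7,8-trimethoxy-2-oxo-2H-chromen-4-yl trifluoromethanesulfonate F2. Suzuki–Miyaura coupling of F2 with [3-(benzyloxy)-4-methoxyphenyl]boronic acid F3 (from 7 and trimethyl borate) with Pd(PPh3)4 and K2CO3 in dioxane–water at 80 °C should give 11 without any oxidant.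

Step 3. The likely failure is proton transfer in place of addition. The aryl Grignard reagent may remove an α-hydrogen of the methyl ketone, whose carbonyl is deactivated by the neighbouring phenoxide and screened by the C6 methoxy group, so that 4 returns on work-up. In the second half, acid may reprotonate the electron-rich alkene and start cationic dimerisation. The fallback is a cross-coupling that needs neither carbonyl addition nor acid; it sets out from 4 and 6 and returns at 9. Ketone 4 is condensed with tosylhydrazide in MeOH at 60 °C to N'-[(1E)-1-(2-hydroxy-3,4,6-trimethoxyphenyl)ethylidene]-4-methylbenzenesulfonohydrazide F4. F4 is coupled with 6 under Pd2(dba)3, XPhos and LiOtBu (3.5 equiv) in dioxane at 100 °C. The diazo compound formed in the flask should give a palladium carbene, the aryl group should migrate to the carbene carbon, and β-hydride elimination from the methyl group should give 9 directly.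

Step 1. The likely failure is loss of regiocontrol in the ether cleavage. Both ortho methoxy groups can enter the aluminium chelate, and cleavage at the less hindered one, or at both, would misplace or duplicate the free phenol. The fallback moves the selection from two ethers to two phenols; it sets out from 1 and 2 and returns at 4. Acylation with SnCl4 in CH2Cl2 at −10 °C leaves all four ethers, and 3 is isolated. Both ortho ethers are then cleaved on purpose with excess BCl3 in CH2Cl2 (0 °C to rt) to give 1-(2,6-dihydroxy-3,4-dimethoxyphenyl)ethanone F5. One equivalent of Me2SO4 with K2CO3 in acetone should methylate the less hindered hydroxyl (the one next to ring hydrogen), leaving the crowded, chelated one free, which is 4.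

Step 5. The likely failure is over-reduction: once the benzyl group is gone, hydrogen may add slowly across C3=C4, or the catalyst may be inhibited and the reaction stall. The fallback is a non-reductive cleavage that goes from 11 directly to 12 with no new intermediate: BCl3 with pentamethylbenzene as benzyl cation scavenger in CH2Cl2 at −78 °C. No methyl ether in 11 is ortho or peri to a carbonyl group, so none should be cleaved at that temperature.

## Further compounds

F1 | step 4 | 4-hydroxy-5,7,8-trimethoxy-2H-chromen-2-one | COc1cc(OC)c2c(O)cc(=O)oc2c1OC
F2 | step 4 | 5,7,8-trimethoxy-2-oxo-2H-chromen-4-yl trifluoromethanesulfonate | COc1cc(OC)c2c(OS(=O)(=O)C(F)(F)F)cc(=O)oc2c1OC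
F3 | step 4 | [3-(benzyloxy)-4-methoxyphenyl]boronic acid | COc1ccc(B(O)O)cc1OCc1ccccc1
F4 | step 3 | N'-[(1E)-1-(2-hydroxy-3,4,6-trimethoxyphenyl)ethylidene]-4-methylbenzenesulfonohydrazide | C/C(=N\NS(=O)(=O)c1ccc(C)cc1)c1c(OC)cc(OC)c(OC)c1O
F5 | step 1 | 1-(2,6-dihydroxy-3,4-dimethoxyphenyl)ethanone | CC(=O)c1c(O)cc(OC)c(OC)c1O
F0 | step 5 | none | none
A1 | alternative 1 | (3-benzyloxy-4-methoxyphenyl)(2,4-dihydroxy-3,6-dimethoxyphenyl)methanone | COc1ccc(cc1OCc1ccccc1)C(=O)c1c(OC)cc(O)c(OC)c1O
A2 | alternative 1 | 6-[3-(benzyloxy)-4-methoxyphenyl]-4-methoxy-5-(methoxyacetyl)-2H-pyran-2-one | COCC(=O)c1c(OC)cc(=O)oc1-c1ccc(OC)c(OCc2ccccc2)c1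
A3 | alternative 2 | 4-(3-benzyloxy-4-methoxyphenyl)-2-ethoxy-7-methoxychromane-5,8-diol (mixture of diastereomers) | CCOC1CC(c2ccc(OC)c(OCc3ccccc3)c2)c2c(O)cc(OC)c(O)c2O1
A4 | alternative 2 | 4-{4-[3-(benzyloxy)-4-methoxyphenyl]-2-ethoxy-3,4-dihydro-2H-pyran-6-yl}-4-hydroxy-3-methoxycyclobut-2-en-1-one (mixture of diastereomers) | CCOC1CC(c2ccc(OC)c(OCc3ccccc3)c2)C=C(O1)C1(O)C(OC)=CC1=O
A5 | alternative 3 | 4-[4-methoxy-3-(methylsulfonyloxy)phenyl]-5,7,8-trimethoxy-3,4-dihydrocoumarin (racemic) | O=C1CC(c2ccc(OC)c(OS(C)(=O)=O)c2)c2c(OC)cc(OC)c(OC)c2O1
A6 | alternative 3 | 3-[4-methoxy-3-(methylsulfonyloxy)phenyl]-4,6,7-trimethoxyindan-1-one (racemic) | O=C1CC(c2ccc(OC)c(OS(C)(=O)=O)c2)c2c(OC)cc(OC)c(OC)c21
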